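The coumarin is cut at C3–C4 and O1–C2, and the 2,3-dihydropyran-4-one ring at C4–C5 and O1–C6. The key step exploits the enol-ether oxygen O1 of the pyranone: addition of the lithium alkoxide of (R)-3-hydroxybutanoic Weinreb amide to ethyl buta-2,3-dienoate makes O1–C6 and, without external base, a 3-alkoxy dienolate whose γ-carbon (ring C5, the =CH) acylates the amide carbonyl (ring C4) and closes the ring. The precursor is therefore an acyclic hydroxy amide plus an allenoate; C2 comes from the chiral pool. The resulting pyranonylacetate is then condensed, Knoevenagel fashion, with a citrinin-type quinone methide that carries the side-chain stereodiad.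

Key step: step 8

Assumption: the quinone methide made in step 6 is written in its anhydro form; in wet solvents it equilibrates with its hydrate (the lactol), which should react in the same way in the last step.

Step 1
Reactants: 1 5-bromo-1,3-dimethoxy-2-methylbenzene
Product: 3 1-bromo-3,5-dimethoxy-2,4-dimethylbenzene, via aryllithium 2 (not isolated)
Conditions: LiN(i-Pr)2 (LDA), THF, −78 °C; then MeI, −78 °C → rt
Reagents that add atoms: iodomethane, CI
Why: Directed ortho-metalation: the ring hydrogen flanked by Br and OMe is the most acidic position, so LDA should lithiate it at −78 °C (below the temperature of benzyne formation) and MeI then alkylates the aryllithium; no stereocentre is involved.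

Step 2
Reactants: 3 1-bromo-3,5-dimethoxy-2,4-dimethylbenzene; 4 (2R,3R)-2,3-dimethyloxirane
Product: 6 (2R,3R)-3-(3,5-dimethoxy-2,4-dimethylphenyl)butan-2-ol, via Grignard reagent 5 (not isolated)
Conditions: Mg, THF, 50 °C; then CuI (10 mol %), 4, −30 °C → rt; then 1 M HCl
Reagents that add atoms: none
Why: Copper-catalysed Grignard opening of an epoxide (SN2): the two carbons of the C2-symmetric trans-epoxide are equivalent and the aryl group enters with inversion, which sets the benzylic centre as R, while the carbinol centre keeps the R configuration of 4 and is corrected in steps 3 and 4.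

Step 3
Reactants: 6 (2R,3R)-3-(3,5-dimethoxy-2,4-dimethylphenyl)butan-2-ol
Product: 7 (3R)-3-(3,5-dimethoxy-2,4-dimethylphenyl)butan-2-one
Conditions: Dess–Martin periodinane, CH2Cl2, 0 °C → rt
Reagents that add atoms: none
Why: Dess–Martin oxidation is neutral and fast, so the wrongly configured carbinol is erased without enolisation of the neighbouring benzylic stereocentre.

Step 4
Reactants: 7 (3R)-3-(3,5-dimethoxy-2,4-dimethylphenyl)butan-2-one
Product: 8 (2S,3R)-3-(3,5-dimethoxy-2,4-dimethylphenyl)butan-2-ol
Conditions: LiBH(s-Bu)3 (L-Selectride), THF, −78 °C; then H2O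
Reagents that add atoms: none
Why: Felkin–Anh-controlled hydride reduction: the bulky borohydride attacks the carbonyl anti to the aryl group on the α-stereocentre, which should give the (2S) carbinol, that is the syn (threo) diastereomer that the epoxide opening cannot deliver directly.

Step 5
Reactants: 8 (2S,3R)-3-(3,5-dimethoxy-2,4-dimethylphenyl)butan-2-ol
Product: 9 5-[(2R,3S)-3-hydroxybutan-2-yl]-2,4-dimethylbenzene-1,3-diol
Conditions: BBr3, CH2Cl2, −78 → 0 °C; then H2O
Reagents that add atoms: none
Why: BBr3 demethylation (Lewis acid-assisted SN2 cleavage of aryl methyl ethers): both methoxy groups are cleaved at low temperature while the secondary alcohol is held as a borate ester and returns on hydrolysis, with both stereocentres untouched.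

Step 6
Reactants: 9 5-[(2R,3S)-3-hydroxybutan-2-yl]-2,4-dimethylbenzene-1,3-diol
Product: 11 (3S,4R)-8-hydroxy-3,4,5,7-tetramethyl-3,4-dihydro-6H-isochromen-6-one, via ethoxy acetal 10 (not isolated)
Conditions: HC(OEt)3, CF3CO2H, 0 °C → rt; then H2O
Reagents that add atoms: triethyl orthoformate, CCOC(OCC)OCC
Why: Electrophilic aromatic formylation with an orthoformate at the only free ring carbon (ortho and para to the two hydroxyls): the side-chain hydroxyl captures the new carbon as cyclic acetal 10 and loss of ethanol, pushed by the para hydroxyl, should give the quinone methide, a masked salicylaldehyde, without touching the stereocentres.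

Step 7
Reactants: 12 methyl (3R)-3-hydroxybutanoate
Product: 13 (3R)-3-hydroxy-N-methoxy-N-methylbutanamide
Conditions: MeNH(OMe)·HCl, i-PrMgCl, THF, −20 → 0 °C; then 1 M HCl
Reagents that add atoms: N,O-dimethylhydroxylamine hydrochloride, CNOC.Cl
Why: Weinreb amide formation by aminolysis of the ester with the chloromagnesium amide of N,O-dimethylhydroxylamine, which tolerates the free hydroxyl as its magnesium alkoxide and does not touch the stereocentre.

Step 8
Reactants: 13 (3R)-3-hydroxy-N-methoxy-N-methylbutanamide; 14 ethyl buta-2,3-dienoate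
Product: 18 ethyl 2-[(2R)-2-methyl-4-oxo-3,4-dihydro-2H-pyran-6-yl]acetate, via lithium alkoxide 15 (not isolated), via lithium dienolate 16 (not isolated), via tetrahedral adduct 17 (not isolated)
Conditions: n-BuLi (1.0 equiv), THF, −78 °C; then 14 (slow addition), −78 → 0 °C; then 1 M HCl, rt
Reagents that add atoms: none
Why: Proposed new method: alkoxide 15 adds to the central carbon of the allenoate (oxa-Michael, forming O1–C6) and thereby generates, with no external base, the 3-alkoxy dienolate 16, whose γ-carbon (future C5) attacks the Weinreb carbonyl (future C4) to give the chelated tetrahedral adduct 17; acid work-up releases the ketone and moves the double bond into the ring. The closest known reaction types are the Michael–Dieckmann (Fiesselmann-type) annulation of hydroxy or mercapto esters with acetylenic esters and the γ-acylation of lithium dienolates of 3-alkoxycrotonates. The ring closes in the 6-(enolendo)-exo-trig mode. No new stereocentre remains: C2 comes from 13 with retention because its C–O bond is never broken, and the hemiaminal carbon of 17 collapses to the carbonyl. The step needs γ- over α-acylation (α-attack would give the isomeric 5-carboxylate) and cyclisation over protonation, β-elimination or Michael oligomerisation; the 3-alkoxy group raises the nucleophilicity of the unhindered CH2 terminus, and the absence of any proton source or free base (the alkoxide is consumed, the leaving group stays bound in 17) should suppress the other paths.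

Step 9
Reactants: 11 (3S,4R)-8-hydroxy-3,4,5,7-tetramethyl-3,4-dihydro-6H-isochromen-6-one; 18 ethyl 2-[(2R)-2-methyl-4-oxo-3,4-dihydro-2H-pyran-6-yl]acetate
Product: 20 7-hydroxy-5-[(2R,3S)-3-hydroxybutan-2-yl]-6,8-dimethyl-3-[(2R)-2-methyl-4-oxo-3,4-dihydro-2H-pyran-6-yl]-2H-chromen-2-one, via arylidene ester 19 (not isolated)
Conditions: piperidine (20 mol %), AcOH (20 mol %), EtOH, 60 °C
Reagents that add atoms: none
Why: Knoevenagel condensation with lactonisation (coumarin synthesis): C1 of the quinone methide reacts as the masked aldehyde carbon with the doubly activated CH2 of 18, opening of the O2–C1 bond (retro-oxa-Michael) gives arylidene ester 19, and the C8 hydroxyl of 11 (ortho to the new alkene) then closes the lactone with loss of ethanol, all without touching a stereocentre.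

Compound list

1 | 5-bromo-1,3-dimethoxy-2-methylbenzene | COc1cc(Br)cc(OC)c1C | starting material
2 | (6-bromo-2,4-dimethoxy-3-methylphenyl)lithium | [Li]c1c(Br)cc(OC)c(C)c1OC | intermediate
3 | 1-bromo-3,5-dimethoxy-2,4-dimethylbenzene | Cc1c(Br)cc(OC)c(C)c1OC | intermediate
4 | (2R,3R)-2,3-dimethyloxirane | C[C@H]1O[C@@H]1C | starting material
5 | bromo(3,5-dimethoxy-2,4-dimethylphenyl)magnesium | Br[Mg]c1cc(OC)c(C)c(OC)c1C | intermediate
6 | (2R,3R)-3-(3,5-dimethoxy-2,4-dimethylphenyl)butan-2-ol | COc1cc([C@@H](C)[C@@H](C)O)c(C)c(OC)c1C | intermediate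
7 | (3R)-3-(3,5-dimethoxy-2,4-dimethylphenyl)butan-2-one | COc1cc([C@@H](C)C(C)=O)c(C)c(OC)c1C | intermediate
8 | (2S,3R)-3-(3,5-dimethoxy-2,4-dimethylphenyl)butan-2-ol | COc1cc([C@@H](C)[C@H](C)O)c(C)c(OC)c1C | intermediate
9 | 5-[(2R,3S)-3-hydroxybutan-2-yl]-2,4-dimethylbenzene-1,3-diol | Cc1c(O)cc([C@@H](C)[C@H](C)O)c(C)c1O | intermediate
10 | (3S,4R)-1-ethoxy-3,4,5,7-tetramethyl-3,4-dihydro-1H-isochromene-6,8-diol (either configuration at C1) | CCOC1O[C@@H](C)[C@H](C)c2c(C)c(O)c(C)c(O)c12 | intermediate
11 | (3S,4R)-8-hydroxy-3,4,5,7-tetramethyl-3,4-dihydro-6H-isochromen-6-one | C[C@@H]1OC=C2C(O)=C(C)C(=O)C(C)=C2[C@H]1C | intermediate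
12 | methyl (3R)-3-hydroxybutanoate | C[C@@H](O)CC(=O)OC | starting material
13 | (3R)-3-hydroxy-N-methoxy-N-methylbutanamide | C[C@@H](O)CC(=O)N(C)OC | intermediate
14 | ethyl buta-2,3-dienoate | C=C=CC(=O)OCC | starting material
15 | lithium (2R)-4-[methoxy(methyl)amino]-4-oxobutan-2-olate | C[C@@H](O[Li])CC(=O)N(C)OC | intermediate
16 | lithium 1-ethoxy-3-{[(2R)-4-[methoxy(methyl)amino]-4-oxobutan-2-yl]oxy}buta-1,3-dien-1-olate | [Li]OC(OCC)=CC(=C)O[C@H](C)CC(=O)N(C)OC | intermediate
17 | lithium (2R)-6-(2-ethoxy-2-oxoethylidene)-4-[methoxy(methyl)amino]-2-methyloxan-4-olate (either configuration at C4) | CCOC(=O)C=C1CC(O[Li])(N(C)OC)C[C@@H](C)O1 | intermediate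
18 | ethyl 2-[(2R)-2-methyl-4-oxo-3,4-dihydro-2H-pyran-6-yl]acetate | CCOC(=O)CC1=CC(=O)C[C@@H](C)O1 | intermediate
19 | ethyl 3-{2,4-dihydroxy-6-[(2R,3S)-3-hydroxybutan-2-yl]-3,5-dimethylphenyl}-2-[(2R)-2-methyl-4-oxo-3,4-dihydro-2H-pyran-6-yl]prop-2-enoate | CCOC(=O)C(=Cc1c(O)c(C)c(O)c(C)c1[C@@H](C)[C@H](C)O)C1=CC(=O)C[C@@H](C)O1 | intermediate
20 | 7-hydroxy-5-[(2R,3S)-3-hydroxybutan-2-yl]-6,8-dimethyl-3-[(2R)-2-methyl-4-oxo-3,4-dihydro-2H-pyran-6-yl]-2H-chromen-2-one (CNP0291478.1) | Cc1c(O)c(C)c2oc(=O)c(C3=CC(=O)C[C@@H](C)O3)cc2c1[C@@H](C)[C@H](C)O | target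

Total step count: 9. Longest linear sequence: 7 steps (steps 1, 2, 3, 4, 5, 6 and 9); steps 7 and 8 form the second branch.

The three steps most likely to fail

Step 8 (Proposed new method). The dienolate may acylate through its α-carbon instead of its γ-carbon, may transfer a proton from the CH2 next to the amide and then expel the vinylogous carboxylate by β-elimination, or may add to a second molecule of allenoate. The fallback sets out from 13 and comes back at 18, using known chemistry. Compound 13 is silylated (TBSCl, imidazole, DMF) to (3R)-3-[(tert-butyldimethylsilyl)oxy]-N-methoxy-N-methylbutanamide F1. The dianion of ethyl acetoacetate (NaH then n-BuLi, THF, 0 °C) is acylated at its terminal carbon by F1 to give ethyl (7R)-7-[(tert-butyldimethylsilyl)oxy]-3,5-dioxooctanoate F2. CF3CO2H in wet CH2Cl2 then removes the silyl group and cyclodehydrates the hydroxy diketone to 18. In this variant the C4–C5 bond is made first and the ring is closed at O1–C6.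

Step 9. The union may stop at the 1-substituted isochroman, because re-addition of the side-chain hydroxyl to the arylidene can outrun lactonisation. The amine may also open the pyranone by conjugate addition. The fallback sets out from 8 and comes back at 20, bypassing 9 and 11. Compound 8 is acetylated (Ac2O, pyridine, DMAP) to (2S,3R)-3-(3,5-dimethoxy-2,4-dimethylphenyl)butan-2-yl acetate F3. Rieche formylation (Cl2CHOMe, TiCl4, CH2Cl2, −78 → 0 °C) at the one free ring carbon gives (2S,3R)-3-(2-formyl-3,5-dimethoxy-4,6-dimethylphenyl)butan-2-yl acetate F4. BBr3 at −78 → −20 °C gives (2S,3R)-3-(2-formyl-3,5-dihydroxy-4,6-dimethylphenyl)butan-2-yl acetate F5, a true salicylaldehyde that cannot form a lactol. Knoevenagel condensation with lactonisation with 18 (piperidine, AcOH, EtOH) gives (2S,3R)-3-{7-hydroxy-6,8-dimethyl-3-[(2R)-2-methyl-4-oxo-3,4-dihydro-2H-pyran-6-yl]-2-oxo-2H-chromen-5-yl}butan-2-yl acetate F6. K2CO3 in MeOH at 0 °C removes the acetate to give 20.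

Step 5. The borate-activated secondary alcohol may be substituted by bromide with participation of the neighbouring electron-rich aryl ring, which would scramble or destroy both side-chain stereocentres. The fallback sets out from 8 and comes back at 11, bypassing 9 and 10. Compound 8 is first cyclised with HC(OMe)3 and BF3·OEt2 (CH2Cl2, 0 °C; intramolecular formylation at the orthoester level, oxa-Pictet–Spengler type) to (3S,4R)-1,6,8-trimethoxy-3,4,5,7-tetramethyl-3,4-dihydro-1H-isochromene F7, in which the alcohol oxygen is tied up in the acetal. BBr3 followed by water then cleaves the three methyl ethers and should give 11 directly.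

Further compounds
F1 | step 8 | (3R)-3-[(tert-butyldimethylsilyl)oxy]-N-methoxy-N-methylbutanamide | C[C@@H](O[Si](C)(C)C(C)(C)C)CC(=O)N(C)OC
F2 | step 8 | ethyl (7R)-7-[(tert-butyldimethylsilyl)oxy]-3,5-dioxooctanoate | CCOC(=O)CC(=O)CC(=O)C[C@@H](C)O[Si](C)(C)C(C)(C)C
F3 | step 9 | (2S,3R)-3-(3,5-dimethoxy-2,4-dimethylphenyl)butan-2-yl acetate | COc1cc([C@@H](C)[C@H](C)OC(C)=O)c(C)c(OC)c1C
F4 | step 9 | (2S,3R)-3-(2-formyl-3,5-dimethoxy-4,6-dimethylphenyl)butan-2-yl acetate | COc1c(C=O)c([C@@H](C)[C@H](C)OC(C)=O)c(C)c(OC)c1C
F5 | step 9 | (2S,3R)-3-(2-formyl-3,5-dihydroxy-4,6-dimethylphenyl)butan-2-yl acetate | Oc1c(C=O)c([C@@H](C)[C@H](C)OC(C)=O)c(C)c(O)c1C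
F6 | step 9 | (2S,3R)-3-{7-hydroxy-6,8-dimethyl-3-[(2R)-2-methyl-4-oxo-3,4-dihydro-2H-pyran-6-yl]-2-oxo-2H-chromen-5-yl}butan-2-yl acetate | Cc1c(O)c(C)c2oc(=O)c(C3=CC(=O)C[C@@H](C)O3)cc2c1[C@@H](C)[C@H](C)OC(C)=O
F7 | step 5 | (3S,4R)-1,6,8-trimethoxy-3,4,5,7-tetramethyl-3,4-dihydro-1H-isochromene | COC1O[C@@H](C)[C@H](C)c2c(C)c(OC)c(C)c(OC)c12
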